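**Strategy.** Everything rests on opening coumarin B (primed atoms) at its lactone bond O1'–C8a'. Because the ether oxygen on C7' sits para to C4a', this unmasks a para-disubstituted E-cinnamic acid whose 4-oxygen is bonded to C3 of a finished 6-acetoxy-7-methoxycoumarin (coumarin A). One flavin-photocatalysed aerobic operation should isomerise the alkene to Z and join O1' to C8a', closing the pyranone of coumarin B. The two ortho carbons of the para-substituted ring are equivalent, so only the 7'-aryloxy isomer can form. The precursor is assembled by a Perkin condensation that builds coumarin A together with the diaryl ether, then a Heck coupling that adds the acrylate.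

Key step: step 5

Remark: plain locants refer to coumarin A (6-hydroxy-7-methoxy), primed locants to coumarin B (the 7-oxycoumarin); riboflavin is the natural (−)-form, whose stereocentres have no bearing on the achiral product.

**Step 1**
Reactants: 1 2-hydroxy-4-methoxybenzaldehyde
Product: 3 2,5-dihydroxy-4-methoxybenzaldehyde, via aryl sulfate 2 (not isolated)
Conditions: K2S2O8, aq NaOH, 5 °C → rt; then aq HCl, 90 °C
Reagents that add atoms: potassium peroxodisulfate, [K+].[K+].[O-]S(=O)(=O)OOS(=O)(=O)[O-]
Why: Elbs persulfate oxidation, in which the phenoxide of 1 attacks a peroxide oxygen of peroxodisulfate through C5 (the free position para to the phenol oxygen) and the S–O bond of aryl sulfate 2 is then hydrolysed by hot dilute acid, while the aldehyde, held in alkali as a vinylogous carboxylate, should be spared.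

**Step 2**
Reactants: 3 2,5-dihydroxy-4-methoxybenzaldehyde; 4 (4-bromophenoxy)acetic acid
Product: 7 3-(4-bromophenoxy)-7-methoxy-2-oxo-2H-chromen-6-yl acetate, via mixed anhydride 5 (not isolated), via aryl ester 6 (not isolated)
Conditions: Ac2O (solvent), Et3N, 110–120 °C
Reagents that add atoms: acetic anhydride, CC(=O)OC(C)=O
Why: Perkin (Oglialoro-type) coumarin condensation, in which acid 4 exchanges with Ac2O to mixed anhydride 5, reversible acyl transfer places the aryloxyacetyl group on O2 and an acetyl group on O5, and the O–CH2–C=O methylene of ester 6 (more acidic than an acetyl methyl) condenses with the ortho-formyl group under Et3N and dehydrates to the 3-aryloxycoumarin, the aryl bromide staying inert.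

**Step 3**
Reactants: 7 3-(4-bromophenoxy)-7-methoxy-2-oxo-2H-chromen-6-yl acetate; 8 tert-butyl acrylate
Product: 9 tert-butyl (E)-3-[4-(6-acetoxy-7-methoxy-2-oxo-2H-chromen-3-yloxy)phenyl]prop-2-enoate
Conditions: Pd(OAc)2 (5 mol%), P(o-tol)3 (10 mol%), Et3N, DMF, 100 °C
Reagents that add atoms: none
Why: Mizoroki–Heck coupling, in which zerovalent palladium formed in situ inserts into the aryl C–Br bond, syn-carbopalladation at the unsubstituted acrylate carbon and syn-β-hydride elimination give the E-cinnamate, and the anhydrous amine base should leave the aryl acetate and the lactone untouched.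

**Step 4**
Reactants: 9 tert-butyl (E)-3-[4-(6-acetoxy-7-methoxy-2-oxo-2H-chromen-3-yloxy)phenyl]prop-2-enoate
Product: 10 (E)-3-[4-(6-acetoxy-7-methoxy-2-oxo-2H-chromen-3-yloxy)phenyl]prop-2-enoic acid
Conditions: CF3CO2H, CH2Cl2, rt
Reagents that add atoms: none
Why: Acidolysis of a tert-butyl ester proceeds by alkyl–oxygen cleavage through the tert-butyl cation (lost as isobutene) and needs neither water nor a nucleophile, so the aryl acetate, the lactone and the diaryl ether should survive.

**Step 5**
Reactants: 10 (E)-3-[4-(6-acetoxy-7-methoxy-2-oxo-2H-chromen-3-yloxy)phenyl]prop-2-enoic acid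
Product: 12 7-methoxy-2-oxo-3-[(2-oxo-2H-chromen-7-yl)oxy]-2H-chromen-6-yl acetate, via Z-acid 11 (not isolated)
Conditions: (−)-riboflavin (10 mol%), O2 (1 atm), MeCN/MeOH 1:1, 402 nm LEDs, rt
Reagents that add atoms: none
Why: Triplet energy transfer from photoexcited riboflavin to the styrene-type chromophore of 10 should give Z-acid 11, which places the carboxyl group beside the ortho C–H at C8a'. Excited flavin then removes one electron from 11, the carboxyl oxygen O1' bonds to C8a', and the cyclohexadienyl radical (delocalised onto C4a' and the enoate) loses a second electron and the C8a' proton, restoring the aromatic ring while O2 reoxidises the reduced flavin and ends as H2O2. The closest known reaction type is the flavin-photocatalysed isomerisation and aerobic oxidative cyclisation of E-cinnamic acids to coumarins, so only the efficiency is open, because this acid has no β-substituent and O1' bonds meta to the aryloxy donor. The ring closed is the pyranone of coumarin B, by a six-membered O–C(sp2) closure onto the arene (formally 6-endo-trig with respect to C4a'=C8a'). No stereocentre is formed, and the Z geometry created by light is locked in the ring. Site selectivity is fixed because the two carbons ortho to the side chain are equivalent; chemoselectivity over coumarin A is helped by its electron-poor lactone and 6-acetoxy group, by its expected weak absorption at 402 nm, and by the neutral medium that keeps the acetate in place.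

**Step 6**
Reactants: 12 7-methoxy-2-oxo-3-[(2-oxo-2H-chromen-7-yl)oxy]-2H-chromen-6-yl acetate
Product: 13 6-hydroxy-7-methoxy-3-[(2-oxo-2H-chromen-7-yl)oxy]-2H-chromen-2-one
Conditions: K2CO3, MeOH, 0 °C → rt; then 1 M HCl
Reagents that add atoms: none
Why: Base-mediated transesterification of the aryl acetate is fast because the phenoxide is a good leaving group, and any lactone that opens to a Z-configured 2-hydroxycinnamate under base should reclose on acidification.

**Compound list**
1 | 2-hydroxy-4-methoxybenzaldehyde | COc1ccc(C=O)c(O)c1 | starting material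
2 | potassium 5-formyl-4-hydroxy-2-methoxyphenyl sulfate | COc1cc(O)c(C=O)cc1OS(=O)(=O)[O-].[K+] | intermediate
3 | 2,5-dihydroxy-4-methoxybenzaldehyde | COc1cc(O)c(C=O)cc1O | intermediate
4 | (4-bromophenoxy)acetic acid | OC(=O)COc1ccc(Br)cc1 | starting material
5 | acetic (4-bromophenoxy)acetic anhydride | CC(=O)OC(=O)COc1ccc(Br)cc1 | intermediate
6 | 4-acetoxy-2-formyl-5-methoxyphenyl (4-bromophenoxy)acetate | COc1cc(OC(=O)COc2ccc(Br)cc2)c(C=O)cc1OC(C)=O | intermediate
7 | 3-(4-bromophenoxy)-7-methoxy-2-oxo-2H-chromen-6-yl acetate | COc1cc2oc(=O)c(Oc3ccc(Br)cc3)cc2cc1OC(C)=O | intermediate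
8 | tert-butyl acrylate | C=CC(=O)OC(C)(C)C | starting material
9 | tert-butyl (E)-3-[4-(6-acetoxy-7-methoxy-2-oxo-2H-chromen-3-yloxy)phenyl]prop-2-enoate | COc1cc2oc(=O)c(Oc3ccc(/C=C/C(=O)OC(C)(C)C)cc3)cc2cc1OC(C)=O | intermediate
10 | (E)-3-[4-(6-acetoxy-7-methoxy-2-oxo-2H-chromen-3-yloxy)phenyl]prop-2-enoic acid | COc1cc2oc(=O)c(Oc3ccc(/C=C/C(=O)O)cc3)cc2cc1OC(C)=O | intermediate
11 | (Z)-3-[4-(6-acetoxy-7-methoxy-2-oxo-2H-chromen-3-yloxy)phenyl]prop-2-enoic acid | COc1cc2oc(=O)c(Oc3ccc(/C=C\C(=O)O)cc3)cc2cc1OC(C)=O | intermediate
12 | 7-methoxy-2-oxo-3-[(2-oxo-2H-chromen-7-yl)oxy]-2H-chromen-6-yl acetate | COc1cc2oc(=O)c(Oc3ccc4ccc(=O)oc4c3)cc2cc1OC(C)=O | intermediate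
13 | 6-hydroxy-7-methoxy-3-[(2-oxo-2H-chromen-7-yl)oxy]-2H-chromen-2-one | COc1cc2oc(=O)c(Oc3ccc4ccc(=O)oc4c3)cc2cc1O | target

**Step count and risks**
Total step count: 6. Longest linear sequence: 6 steps (1 → 3 → 7 → 9 → 10 → 12 → 13).

Steps most likely to fail:

1. Step 5. The photostationary mixture may hold too little Z-acid without a β-substituent, the C–O bond formation meta to the donor may be slow, and oxidative cleavage of the alkene by the flavin/O2 system may outrun lactonisation. The fallback gives up the late lactonisation and brings coumarin B in ready-made; it sets out from 3 and comes back at 12. Commercial umbelliferone (7-hydroxycoumarin) would be O-alkylated with tert-butyl bromoacetate (K2CO3, acetone, reflux) to tert-butyl (2-oxo-2H-chromen-7-yloxy)acetate F1, and CF3CO2H in CH2Cl2 would release (2-oxo-2H-chromen-7-yloxy)acetic acid F2. Perkin condensation of 3 with this acid in Ac2O/Et3N at 110–120 °C, exactly as in step 2, should then give 12, which enters step 6.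

2. Step 1. Conversion in the persulfate oxidation may stay low, and the hydroquinone-type product may be over-oxidised to quinonoid material during reaction or hydrolysis. The fallback replaces the direct C–H oxygenation by halogenation and C–O coupling; it sets out from 1 and comes back at 3. Bromination of 1 (Br2, NaOAc, AcOH, rt) para to the phenol should give 5-bromo-2-hydroxy-4-methoxybenzaldehyde F3. Ullmann-type copper-catalysed hydroxylation (Cu(acac)2, N,N'-bis(4-hydroxy-2,6-dimethylphenyl)oxalamide, LiOH, DMSO/H2O, 80–100 °C, argon; then dilute HCl) would then convert the C–Br bond into the C5 hydroxyl of 3. The model is the classical copper-mediated hydrolysis of halogenated hydroxybenzaldehydes in hot alkali.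

3. Step 2. Acyl groups may scramble in hot anhydride, leaving the aryloxyacetyl group on O5 or letting an O2-acetyl condense to the 3-unsubstituted coumarin, and the electron-rich aldehyde may decompose thermally. The fallback separates the events at ambient temperature; it sets out from 3 and comes back at 7. Ac2O (1.0 equiv) with pyridine in CH2Cl2 at 0 °C should acetylate the free 5-hydroxyl in preference to the chelated 2-hydroxyl, giving 5-acetoxy-2-hydroxy-4-methoxybenzaldehyde F4. Esterification with 4 (EDC·HCl, catalytic DMAP, CH2Cl2, rt) would give aryl ester 6, this time isolated, and DBU in MeCN at rt should close it by intramolecular Knoevenagel condensation to 7.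

**Further compounds**
F1 | step 5 | tert-butyl (2-oxo-2H-chromen-7-yloxy)acetate | CC(C)(C)OC(=O)COc1ccc2ccc(=O)oc2c1
F2 | step 5 | (2-oxo-2H-chromen-7-yloxy)acetic acid | OC(=O)COc1ccc2ccc(=O)oc2c1
F3 | step 1 | 5-bromo-2-hydroxy-4-methoxybenzaldehyde | COc1cc(O)c(C=O)cc1Br
F4 | step 2 | 5-acetoxy-2-hydroxy-4-methoxybenzaldehyde | COc1cc(O)c(C=O)cc1OC(C)=O
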